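If two flasks with the same substrate charge are compared at one conversion instead of at one time, the reagent used can be reckoned from the stoichiometry, and free catalyst is what remains to be reckoned.

| flask | left-handed substrate | right-handed substrate | reagent | free catalyst | impurity | remark |
|---|---|---|---|---|---|---|
| larch | 0.14 M | 0.14 M | 1 equiv | 0.5 mol% | 0.35 mM | run made earlier |
| birch | 0.14 M | 0.14 M | 1 equiv | 0.75 mol% | 0.35 mM | run made earlier |
| flask | 0.14 M | 0.14 M | 1.00 equiv | 1 mol% | 0.35 mM |  |

- larch (time / min: left-handed product / %): 3.00: 3.2; 6.00: 5.6; 10.0: 6.2; 15.0: 7.6; 20.0: 7.3; 25.0: 7.0
- birch (time / min: left-handed product / %): 2.00: 6.1; 3.00: 7.9; 4.00: 8.2; 6.00: 10.0; 10.0: 13.0; 15.0: 13.5; 25.0: 13.2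

(each reading ± 0.5 percentage points)

1. apparent order in reagent when 20 % of the left-handed substrate and right-handed substrate together are converted (percent change of the rate of making left-handed product for one percent more reagent charged)
2. factor on the rate of making left-handed product when 20 % of the left-handed substrate and right-handed substrate together are converted if free catalyst is charged twice over

- free catalyst is single-handed; left-handed substrate and right-handed substrate are mirror images of each other, charged as a racemate, each of them at the stated concentration
- the earlier runs were read with a standard deviation of 0.5 percentage points
- no earlier run changes the charge of reagent; that part of a forecast is a guess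

Take the main step first, the making of left-handed product from reagent, free catalyst and left-handed substrate, with the rate proportional to each. Taking one reagent per substrate converted, 20 % conversion leaves 60.0 % of the reagent in the flask. One percent more reagent charged therefore raises what is left by 1.67 percent, and this is the order. Doubling the catalyst would simply give a factor of 2.

Next comes the impurity, a catalyst poison. The birch plateau, as read, stands 1.81 times the larch plateau, while the catalyst charges differ by a factor of 1.50 and the catalyst left after subtracting the impurity by a factor of 2.00. So the impurity is taken to remove its own amount at once, leaving 0.700 mM in birch, 1.05 mM in the flask and 2.45 mM with the doubled charge.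

Last comes a death of free catalyst, which is how this reckoning reads the plateaus. Scaling the birch plateau gives the flask a left-handed stall of 19.8 %. Guessing that right-handed product adds half as much puts the total stall at 29.7 %. If death keeps pace with conversion, the catalyst lost by the mark, the amount dying per unit of conversion times the conversion reached, is 0.707 mM, whatever the catalyst charge. The factor for doubling is then 5.08. If death also takes one reagent, a guess, the order stays at 1.67.

The forecast gave 1 and 20, differing from this reckoning, and held that “little active catalyst remains there”.

The simulation gives 1.7 and 5.53.

    reagent + free catalyst + right-handed substrate → free catalyst + right-handed product (k = 5.40 L² mol⁻² s⁻¹)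
    free catalyst + impurity → spent catalyst A (k = 190 L mol⁻¹ s⁻¹)
    reagent + free catalyst + left-handed substrate → free catalyst + left-handed product (k = 15.0 L² mol⁻² s⁻¹)
    reagent + free catalyst → spent catalyst B (k = 0.0330 L mol⁻¹ s⁻¹)

At 20 % conversion, reached at 6.00 min, the flask holds 25.0 % of its catalyst as spent catalyst A and 52.9 % as spent catalyst B, which is 0.741 mM of spent catalyst B where the reckoning had 0.707 mM lost, and taking that amount from both catalyst figures gives a factor of 5.53. Reagent goes 2.4 times faster into left-handed product than into right-handed product at 2.33 min, and at 200 min the flask holds 19.0 % left-handed product against 7.89 % right-handed product.

(The earlier runs and the new flask stem from a simulated flask for an exercise, and the scatter is random.)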